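The data stem from a simulated flask for an exercise, noise included.

A small charge of precatalyst, 5 mol%, sits in a racemate of left-handed and right-handed substrate, with partner at 1 equiv on the left-handed substrate. The catalyst it gives is single-handed. You want to know how much left-handed product the flask holds at 8.0 d, and which option adds most after that.

| flask | left-handed substrate | right-handed substrate | partner | precatalyst | temperature | remark | time |
|---|---|---|---|---|---|---|---|
| Tuesday's | 1.6 M | 1.6 M | 1 equiv | 5 mol% | 25 °C | the very flask that is asked about, followed so far |  |
| Monday's | 1.6 M | 1.6 M | 1 equiv | 5 mol% | 20 °C | run made earlier |  |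
| flask | 1.6 M | 1.6 M | 1.00 equiv | 5 mol% | 25 °C |  | 8.0 d |

| run | time / d | left-handed product / % | left-handed substrate / % |
|---|---|---|---|
| Tuesday's | 0.500 | 1.4 | 45.5 |
| Tuesday's | 1.25 | 13.5 | 37.9 |
| Tuesday's | 3.00 | 22.9 | 27.2 |
| Tuesday's | 6.00 | 23.8 | 24.4 |
| Monday's | 0.500 | 1.0 | 49.1 |
| Monday's | 1.25 | 7.7 | 39.4 |
| Monday's | 3.00 | 18.7 | 30.8 |
| Monday's | 6.00 | 27.2 | 21.9 |

(each reading ± 1 percentage point)

- dawn: at 8.0 d raise the temperature by 20 K, then wait 2.5 d
- noon: change nothing and wait 2.5 d more
- summer: at 8.0 d add precatalyst, 50.0% of the amount charged, then wait 2.5 d
- dusk: at 8.0 d take out 90% of the left-handed product then present, then wait 2.5 d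

- catalyst is single-handed; left-handed substrate and right-handed substrate are mirror images of each other, charged as a racemate, each of them at the stated concentration
- left-handed product taken out counts as made
- additions bring no volume worth counting

- left-handed product, in percent of the left-handed substrate and right-handed substrate together first charged, at 8.0 d
- which option adds most left-handed product ("none" when 2 percentage points or less is all one gets) (dawn / noon / summer / dusk / none)
- left-handed product present, with what was taken out counted in, in percent of the left-handed substrate and right-handed substrate together first charged, after summer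
- left-handed product present, with what was taken out counted in, in percent of the left-handed substrate and right-handed substrate together first charged, after dusk

Begin with what the charge allows. Left-handed product and left-handed substrate sum to 48.2% at the last reading of Tuesday's run, and to similar values before it. So freeze that sum at the ceiling set by the charge, 50.0%; partner and left-handed substrate are charged equally, so either would be the limiting reagent there. Now define the room, the ceiling minus the left-handed product present: 26 percentage points at the last reading of Tuesday's run.

Then climb the ladder of times in that run. By 0.500 d the product is 1.4%, a short lag. The next slope would fill the ceiling in 3.10 d. The slope from 3.00 d to 6.00 d would fill the room in 87.3 d, far longer. That is a rough reading, because its rise of 0.9 points is smaller than the scatter. It is also far longer than the further wait, so I treat the room as frozen. My own reckoning gives 24.4% at 8.0 d, and noon adds 0.75 points, under the margin. Monday's run at 20 °C reads 27.2% at 6.00 d, more than Tuesday's, so Tuesday's stall is not the ceiling. The readings do not tell me which option opens the room.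

The forecast, a little above mine at 24.8%, names summer, with 31% after summer and 25% after dusk: “Fresh precatalyst restarts conversion”.

The flask gives 25.7%, and the best option is dawn, which adds 12 points; noon, summer and dusk each add 0.89 points, so the flask holds 26.5% after summer and 26.5% after dusk, with what was taken out counted in. At 8.0 d the room in the flask is 24 points, which is 0.779 M, and at 8.00 d the dormant form stands at 0.710 M. Dawn fills 12 points of that room.

    partner + catalyst + left-handed substrate → catalyst + left-handed product (k = 0.680 M⁻² h⁻¹, Ea = 48.0 kJ mol⁻¹)
    partner + catalyst + right-handed substrate → catalyst + right-handed product (k = 0.00360 M⁻² h⁻¹, Ea = 55.0 kJ mol⁻¹)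
    partner + precatalyst → catalyst + spent reagent (k = 0.0110 M⁻¹ h⁻¹, Ea = 74.0 kJ mol⁻¹)
    partner ⇌ dormant form (K = 13.0, k = 0.0160 h⁻¹, Ea = 112 kJ mol⁻¹, ΔH = −59.0 kJ mol⁻¹)
    (constants at 25 °C)

A repeat at 50 °C has the same charges, so the same ceiling of 50.0% bounds its product. It makes 45.7%, leaving that flask a room of 0.137 M, with dormant form at 0.0292 M.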